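Enabling feature: flavone ring A is a phloroglucinol. Its C6 lies between the C5 and C7 oxygens, para to the C8a oxygen (O1), and carries C5' of ring B' (the catechol ring on flavanone C2). A vinylketene and an aryl ynol ether assemble this 2-arylresorcinol with a third, para oxygen in one operation.
Cuts, from the end: flavanone O1–C2 (oxa-Michael) and C2–C3 (Knoevenagel); flavone C4–C4a, C3–C4 and O1–C2 (carbonylative alkyne annulation); flavone ring A at C6–C7, C7–C8 and C5–C4a (benzannulation). The hindered C6–C5' bond is thereby traced back to a plain aryl–alkyne bond.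
Forward order: ring B' (from 5-iodovanillin), then flavone ring A (step 8), then flavone ring C together with ring B (step 13), then flavanone ring C onto the ring A of phloroacetophenone (steps 17 and 18).
Stereochemistry: the single stereocentre, flavanone C2 (S), comes from a cinchona-thiourea-catalysed oxa-Michael closure of a tert-butyl β-ketoester alkylidene. Afterwards it meets only acid and neutral hydrogenolysis.
Protection: all eight phenols travel as benzyl ethers and are freed in the last step. Only the oxygen that becomes flavone O1 is carried as an allyl ether, so that it alone can be released after the benzannulation.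
Key step: step 8

Assumption 1: the quinidine-derived thiourea is taken to give the 2S series. The sense is checked on a model alkylidene, and the quinine-derived pseudoenantiomer is used if it proves opposite.
Assumption 2: the C6–C5' axis (three ortho oxygens, one ortho hydrogen) is treated as configurationally labile, since the target carries no axial descriptor.
Abbreviations: Bn = benzyl; TIPS = triisopropylsilyl; Ar = 2,3-bis(benzyloxy)-5-(1,3-dioxolan-2-yl)phenyl; Fl = 5,7-bis(benzyloxy)-2-[3,4-bis(benzyloxy)phenyl]-4-oxo-4H-chromen-6-yl.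

Step 1
Reactants: 1 5-iodovanillin (4-hydroxy-3-iodo-5-methoxybenzaldehyde)
Product: 2 3,4-dihydroxy-5-iodobenzaldehyde
Conditions: AlCl3, pyridine, CH2Cl2, reflux; then aq. HCl
Reagents that add atoms: none
Why: Chelation-assisted aryl methyl ether cleavage, in which AlCl3 binds the ortho hydroxy/methoxy pair and pyridine removes the methyl group by SN2 attack, is a standard demethylation of 5-halovanillins that leaves the aldehyde and the iodide untouched.

Step 2
Reactants: 2 3,4-dihydroxy-5-iodobenzaldehyde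
Product: 3 3,4-bis(benzyloxy)-5-iodobenzaldehyde
Conditions: BnBr, K2CO3, DMF, 60 °C
Reagents that add atoms: benzyl bromide BrCc1ccccc1
Why: Double Williamson etherification of the catechol installs the two benzyl ethers that stay until the last step.

Step 3
Reactants: 3 3,4-bis(benzyloxy)-5-iodobenzaldehyde
Product: 4 2-[3,4-bis(benzyloxy)-5-iodophenyl]-1,3-dioxolane
Conditions: HOCH2CH2OH, p-TsOH·H2O (cat.), toluene, reflux, Dean–Stark trap
Reagents that add atoms: ethylene glycol OCCO
Why: Acid-catalysed acetalisation driven by azeotropic removal of water masks the aldehyde against the organometallic reagents of steps 4 and 5, and benzyl ethers and the aryl iodide are inert to catalytic acid.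

Step 4
Reactants: 4 2-[3,4-bis(benzyloxy)-5-iodophenyl]-1,3-dioxolane
Product: 5 2-[3,4-bis(benzyloxy)-5-ethynylphenyl]-1,3-dioxolane
Conditions: HC≡CMgBr, ZnBr2, THF, 0 °C; then 4, Pd(PPh3)4 (5 mol %), 23 °C
Reagents that add atoms: ethynylmagnesium bromide C#C[Mg]Br
Why: Negishi coupling of ethynylzinc bromide with an aryl iodide under zerovalent palladium catalysis gives the terminal arylacetylene directly, the zinc acetylide being mild enough to spare the acetal and to avoid double arylation.

Step 5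
Reactants: 5 2-[3,4-bis(benzyloxy)-5-ethynylphenyl]-1,3-dioxolane
Product: 8 1-Ar-2-(triisopropylsiloxy)ethyne, via lithium acetylide 6 (not isolated), via lithium ynolate 7 (not isolated)
Conditions: n-BuLi (1.0 equiv), THF, −78 °C; t-BuOOLi (from t-BuOOH and LiN(SiMe3)2), −78 to 0 °C; TIPSOTf, −78 to 0 °C
Reagents that add atoms: tert-butyl hydroperoxide CC(C)(C)OO; triisopropylsilyl triflate CC(C)[Si](OS(=O)(=O)C(F)(F)F)(C(C)C)C(C)C
Why: Oxidation of a lithium acetylide by lithium tert-butyl peroxide (attack of the acetylide on the peroxide oxygen) is a known entry to ynolates, the bulky silyl triflate traps the ynolate on oxygen, and no excess alkyllithium is present that could metalate the benzyl ethers or the ring.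

Step 6
Reactants: 9 acetone; 10 ethoxyacetylene
Product: 12 3-ethoxycyclobut-2-en-1-one, via ketene 11 (not isolated)
Conditions: acetone vapour over a glowing filament (ketene generator, about 700 °C); gas stream passed into 10, CH2Cl2, 0 °C
Reagents that add atoms: none
Why: Thermal [2+2] cycloaddition of ketene to an ynol ether, in which the nucleophilic CH terminus of 10 bonds to the ketene carbonyl carbon, is the known preparation of this cyclobutenone.

Step 7
Reactants: 12 3-ethoxycyclobut-2-en-1-one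
Product: 13 3-(allyloxy)cyclobut-2-en-1-one
Conditions: allyl alcohol (solvent), camphorsulfonic acid (cat.), 23 °C, EtOH stripped under reduced pressure; Et3N quench
Reagents that add atoms: allyl alcohol C=CCO
Why: Acid-catalysed alkoxy exchange of a vinylogous ester by addition–elimination at C3, the same pathway as the known acid hydrolysis of 12 to cyclobutane-1,3-dione, is driven by the excess of allyl alcohol and the removal of ethanol and is run well below the temperature at which the ring opens.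

Step 8
Reactants: 8 1-Ar-2-(triisopropylsiloxy)ethyne; 13 3-(allyloxy)cyclobut-2-en-1-one
Product: 18 5-(allyloxy)-2-Ar-3-(triisopropylsiloxy)phenol, via allyloxy vinylketene 14 (not isolated), via vinylcyclobutenone 15 (not isolated), via dienylketene 16 (not isolated), via cyclohexadienone 17 (not isolated)
Conditions: toluene, Ar, 80 °C, 13 (1.2 equiv) added slowly by syringe pump; then 110 °C
Reagents that add atoms: none
Why: Four-electron electrocyclic opening of 13 gives vinylketene 14, whose ketene C=C adds to ynol ether 8 in a [2+2] cycloaddition to give 4-vinylcyclobutenone 15; a second four-electron opening gives dienylketene 16, which closes to cyclohexadienone 17 and tautomerises to phenol 18. This is the Danheiser benzannulation of a cyclobutenone with a trialkylsiloxyalkyne, the known route to resorcinol monosilyl ethers, and the 3-alkoxy group of 13 merely supplies the third oxygen. Flavone ring A is closed by the six-electron disrotatory electrocyclisation of 16, which makes C7–C8 (C7 being the carbon that bears the free hydroxyl), after the [2+2]/ring-opening sequence has made C6–C7 and C5–C4a. No stereocentre is formed. The step needs regioselectivity in the [2+2] event, and the polarisation of the ynol ether secures it: the aryl-bearing carbon is the nucleophilic terminus and bonds to the ketene carbonyl carbon, so that Ar ends between the free hydroxyl and the siloxy group and para to the allyloxy group. Chemoselectivity rests on the ynol ether being a far better ketenophile than the terminal allyl alkene, on slow addition of 13 to keep 14 dilute, and on a ceiling of 110 °C, below the range in which allyl enol ethers or allyl aryl ethers undergo Claisen rearrangement at a useful rate.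

Step 9
Reactants: 18 5-(allyloxy)-2-Ar-3-(triisopropylsiloxy)phenol
Product: 20 5-(allyloxy)-1,3-bis(benzyloxy)-2-Ar-benzene, via resorcinol 19 (not isolated)
Conditions: Bu4NF, DMF, 0 °C; then K2CO3, BnBr, 23 to 50 °C
Reagents that add atoms: benzyl bromide BrCc1ccccc1
Why: Fluoride cleavage of the aryl silyl ether followed by double Williamson etherification caps both oxygens next to the biaryl bond alike, which makes ring A symmetric about that bond and its two CH positions equivalent.

Step 10
Reactants: 20 5-(allyloxy)-1,3-bis(benzyloxy)-2-Ar-benzene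
Product: 21 3,5-bis(benzyloxy)-4-Ar-phenol
Conditions: Pd(PPh3)4 (5 mol %), morpholine, THF, 23 °C
Reagents that add atoms: none
Why: In this Tsuji–Trost deallylation zerovalent palladium ionises the aryl allyl ether and morpholine takes up the allyl group, conditions to which benzyl ethers and the acetal are inert.

Step 11
Reactants: 21 3,5-bis(benzyloxy)-4-Ar-phenol
Product: 22 3,5-bis(benzyloxy)-4-Ar-2-iodophenol
Conditions: N-iodosuccinimide (1.0 equiv), CH2Cl2, −20 to 0 °C
Reagents that add atoms: N-iodosuccinimide O=C1CCC(=O)N1I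
Why: Electrophilic aromatic iodination goes ortho to the free phenol on the most electron-rich ring, where the para position is blocked by Ar, the two ortho positions are equivalent, and one equivalent of reagent at low temperature limits double iodination.

Step 12
Reactants: 23 3,4-bis(benzyloxy)benzaldehyde
Product: 24 1,2-bis(benzyloxy)-4-ethynylbenzene
Conditions: dimethyl (1-diazo-2-oxopropyl)phosphonate, K2CO3, MeOH/THF, 23 °C
Reagents that add atoms: dimethyl (1-diazo-2-oxopropyl)phosphonate COP(=O)(OC)C(=[N+]=[N-])C(C)=O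
Why: Seyferth–Gilbert homologation in the Ohira–Bestmann variant converts the aryl aldehyde into the terminal alkyne under mild carbonate conditions.

Step 13
Reactants: 22 3,5-bis(benzyloxy)-4-Ar-2-iodophenol; 24 1,2-bis(benzyloxy)-4-ethynylbenzene
Product: 26 5,7-bis(benzyloxy)-2-[3,4-bis(benzyloxy)phenyl]-6-Ar-4H-chromen-4-one, via hydroxyaryl ynone 25 (not isolated)
Conditions: PdCl2(dppf) (5 mol %), CO (10 bar), Et2NH/DMF, 80 °C
Reagents that add atoms: carbon monoxide [C-]#[O+]
Why: Palladium-catalysed carbonylative coupling of an ortho-iodophenol with a terminal alkyne (copper-free carbonylative Sonogashira-type reaction) gives ynone 25, which the secondary amine carries by conjugate addition and 6-endo closure of the phenol oxygen into the flavone, a known one-pot flavone synthesis whose basic medium spares acetal and benzyl ethers.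

Step 14
Reactants: 26 5,7-bis(benzyloxy)-2-[3,4-bis(benzyloxy)phenyl]-6-Ar-4H-chromen-4-one
Product: 27 3,4-bis(benzyloxy)-5-Fl-benzaldehyde
Conditions: 1 M aq. HCl, THF, 23 °C
Reagents that add atoms: water O
Why: Acid hydrolysis of the aryl dioxolane is fast because the oxocarbenium ion is stabilised by the para benzyloxy group, while benzyl ethers and the flavone are stable to dilute acid.

Step 15
Reactants: 28 2,4,6-trihydroxyacetophenone
Product: 29 1-[2,4-bis(benzyloxy)-6-hydroxyphenyl]ethan-1-one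
Conditions: BnBr (2.05 equiv), K2CO3, DMF, 23 to 50 °C
Reagents that add atoms: benzyl bromide BrCc1ccccc1
Why: This Williamson etherification is selective because, once the 4-OH and one ortho OH have reacted, the remaining ortho OH is hydrogen-bonded to the ketone and stays free.

Step 16
Reactants: 29 1-[2,4-bis(benzyloxy)-6-hydroxyphenyl]ethan-1-one
Product: 31 tert-butyl 3-[2,4-bis(benzyloxy)-6-hydroxyphenyl]-3-oxopropanoate, via dilithium enolate phenoxide 30 (not isolated)
Conditions: LiN(SiMe3)2 (3.3 equiv), THF, −78 °C; Boc2O (1.05 equiv), −78 to −20 °C; AcOH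
Reagents that add atoms: di-tert-butyl dicarbonate CC(C)(C)OC(=O)OC(=O)OC(C)(C)C
Why: Claisen-type C-acylation of the phenoxide/enolate dianion takes place at the more reactive enolate carbon, and the doubly stabilised β-ketoester enolate is the thermodynamic sink even if some O-acylation occurs first.

Step 17
Reactants: 27 3,4-bis(benzyloxy)-5-Fl-benzaldehyde; 31 tert-butyl 3-[2,4-bis(benzyloxy)-6-hydroxyphenyl]-3-oxopropanoate
Product: 32 tert-butyl 2-[2,4-bis(benzyloxy)-6-hydroxybenzoyl]-3-[3,4-bis(benzyloxy)-5-Fl-phenyl]prop-2-enoate (alkene geometry not controlled; both isomers are used)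
Conditions: piperidine (cat.), AcOH (cat.), 4 Å molecular sieves, toluene, 23 °C
Reagents that add atoms: none
Why: Knoevenagel condensation of the unhindered aryl aldehyde with the β-ketoester under piperidinium acetate catalysis forms flavanone C2–C3 as the alkene, the chelated phenol being too poor a nucleophile to add under these conditions.

Step 18
Reactants: 32 tert-butyl 2-[2,4-bis(benzyloxy)-6-hydroxybenzoyl]-3-[3,4-bis(benzyloxy)-5-Fl-phenyl]prop-2-enoate
Product: 35 (2S)-5,7-bis(benzyloxy)-2-[3,4-bis(benzyloxy)-5-Fl-phenyl]chroman-4-one, via tert-butyl chromanone-3-carboxylate 33 (not isolated), via chromanone-3-carboxylic acid 34 (not isolated)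
Conditions: 1-[3,5-bis(trifluoromethyl)phenyl]-3-[(9R)-6'-methoxycinchonan-9-yl]thiourea (quinidine-derived, 10 mol %), toluene, −25 °C; then p-TsOH·H2O, 80 °C
Reagents that add atoms: none
Why: Bifunctional catalysis of the 6-endo-trig intramolecular oxa-Michael addition (thiourea binds the β-ketoester, quinuclidine activates the phenol) sets C2 as S by catalyst-controlled facial selection on an alkylidene β-ketoester, a known enantioselective flavanone synthesis, and the acid then protonates the catalyst, cleaves the tert-butyl ester and lets the β-keto acid lose CO2 through its enol, so that no base-mediated ring opening can scramble C2.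

Step 19
Reactants: 35 (2S)-5,7-bis(benzyloxy)-2-[3,4-bis(benzyloxy)-5-Fl-phenyl]chroman-4-one
Product: 36 (2S)-2-{3,4-dihydroxy-5-[2-(3,4-dihydroxyphenyl)-5,7-dihydroxy-4-oxo-4H-chromen-6-yl]phenyl}-5,7-dihydroxychroman-4-one (CNP0333260.1)
Conditions: H2 (1 atm), 10% Pd/C, THF/MeOH, 23 °C
Reagents that add atoms: none
Why: Catalytic hydrogenolysis of the eight aryl benzyl ethers in neutral medium neither opens the flavanone (no base) nor reduces the flavone enone at atmospheric pressure, so that C2 stays S.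

Compound list
1 | 5-iodovanillin | COc1cc(C=O)cc(I)c1O | starting material
2 | 3,4-dihydroxy-5-iodobenzaldehyde | O=Cc1cc(O)c(O)c(I)c1 | intermediate
3 | 3,4-bis(benzyloxy)-5-iodobenzaldehyde | O=Cc1cc(OCc2ccccc2)c(OCc2ccccc2)c(I)c1 | intermediate
4 | 2-[3,4-bis(benzyloxy)-5-iodophenyl]-1,3-dioxolane | Ic1cc(C2OCCO2)cc(OCc2ccccc2)c1OCc1ccccc1 | intermediate
5 | 2-[3,4-bis(benzyloxy)-5-ethynylphenyl]-1,3-dioxolane | C#Cc1cc(C2OCCO2)cc(OCc2ccccc2)c1OCc1ccccc1 | intermediate
6 | lithium acetylide of 5 | [Li]C#Cc1cc(C2OCCO2)cc(OCc2ccccc2)c1OCc1ccccc1 | intermediate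
7 | lithium 2-Ar-ethynolate | [Li]OC#Cc1cc(C2OCCO2)cc(OCc2ccccc2)c1OCc1ccccc1 | intermediate
8 | 1-Ar-2-(triisopropylsiloxy)ethyne | CC(C)[Si](OC#Cc1cc(C2OCCO2)cc(OCc2ccccc2)c1OCc1ccccc1)(C(C)C)C(C)C | intermediate
9 | acetone | CC(C)=O | starting material
10 | ethoxyacetylene | CCOC#C | starting material
11 | ketene | C=C=O | intermediate
12 | 3-ethoxycyclobut-2-en-1-one | CCOC1=CC(=O)C1 | intermediate
13 | 3-(allyloxy)cyclobut-2-en-1-one | C=CCOC1=CC(=O)C1 | intermediate
14 | 3-(allyloxy)buta-1,3-dien-1-one | C=CCOC(=C)C=C=O | intermediate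
15 | 4-[1-(allyloxy)vinyl]-2-Ar-3-(triisopropylsiloxy)cyclobut-2-en-1-one (racemic) | O=C1C(c2cc(C3OCCO3)cc(OCc3ccccc3)c2OCc2ccccc2)=C(O[Si](C(C)C)(C(C)C)C(C)C)C1C(=C)OCC=C | intermediate
16 | 5-(allyloxy)-2-Ar-3-(triisopropylsiloxy)hexa-1,3,5-trien-1-one | O=C=C(c1cc(C2OCCO2)cc(OCc2ccccc2)c1OCc1ccccc1)C(O[Si](C(C)C)(C(C)C)C(C)C)=CC(=C)OCC=C | intermediate
17 | 5-(allyloxy)-2-Ar-3-(triisopropylsiloxy)cyclohexa-2,4-dien-1-one | O=C1CC(OCC=C)=CC(O[Si](C(C)C)(C(C)C)C(C)C)=C1c1cc(C2OCCO2)cc(OCc2ccccc2)c1OCc1ccccc1 | intermediate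
18 | 5-(allyloxy)-2-Ar-3-(triisopropylsiloxy)phenol | Oc1cc(OCC=C)cc(O[Si](C(C)C)(C(C)C)C(C)C)c1-c1cc(C2OCCO2)cc(OCc2ccccc2)c1OCc1ccccc1 | intermediate
19 | 5-(allyloxy)-2-Ar-benzene-1,3-diol | Oc1cc(OCC=C)cc(O)c1-c1cc(C2OCCO2)cc(OCc2ccccc2)c1OCc1ccccc1 | intermediate
20 | 5-(allyloxy)-1,3-bis(benzyloxy)-2-Ar-benzene | C=CCOc1cc(OCc2ccccc2)c(-c2cc(C3OCCO3)cc(OCc3ccccc3)c2OCc2ccccc2)c(OCc2ccccc2)c1 | intermediate
21 | 3,5-bis(benzyloxy)-4-Ar-phenol | Oc1cc(OCc2ccccc2)c(-c2cc(C3OCCO3)cc(OCc3ccccc3)c2OCc2ccccc2)c(OCc2ccccc2)c1 | intermediate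
22 | 3,5-bis(benzyloxy)-4-Ar-2-iodophenol | Oc1cc(OCc2ccccc2)c(-c2cc(C3OCCO3)cc(OCc3ccccc3)c2OCc2ccccc2)c(OCc2ccccc2)c1I | intermediate
23 | 3,4-bis(benzyloxy)benzaldehyde | O=Cc1ccc(OCc2ccccc2)c(OCc2ccccc2)c1 | starting material
24 | 1,2-bis(benzyloxy)-4-ethynylbenzene | C#Cc1ccc(OCc2ccccc2)c(OCc2ccccc2)c1 | intermediate
25 | 1-[4,6-bis(benzyloxy)-2-hydroxy-5-Ar-phenyl]-3-[3,4-bis(benzyloxy)phenyl]prop-2-yn-1-one | O=C(C#Cc1ccc(OCc2ccccc2)c(OCc2ccccc2)c1)c1c(O)cc(OCc2ccccc2)c(-c2cc(C3OCCO3)cc(OCc3ccccc3)c2OCc2ccccc2)c1OCc1ccccc1 | intermediate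
26 | 5,7-bis(benzyloxy)-2-[3,4-bis(benzyloxy)phenyl]-6-Ar-4H-chromen-4-one | O=c1cc(-c2ccc(OCc3ccccc3)c(OCc3ccccc3)c2)oc2cc(OCc3ccccc3)c(-c3cc(C4OCCO4)cc(OCc4ccccc4)c3OCc3ccccc3)c(OCc3ccccc3)c12 | intermediate
27 | 3,4-bis(benzyloxy)-5-Fl-benzaldehyde | O=Cc1cc(OCc2ccccc2)c(OCc2ccccc2)c(-c2c(OCc3ccccc3)cc3oc(-c4ccc(OCc5ccccc5)c(OCc5ccccc5)c4)cc(=O)c3c2OCc2ccccc2)c1 | intermediate
28 | 2,4,6-trihydroxyacetophenone | CC(=O)c1c(O)cc(O)cc1O | starting material
29 | 1-[2,4-bis(benzyloxy)-6-hydroxyphenyl]ethan-1-one | CC(=O)c1c(O)cc(OCc2ccccc2)cc1OCc1ccccc1 | intermediate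
30 | dilithium enolate phenoxide of 29 | [Li]OC(=C)c1c(O[Li])cc(OCc2ccccc2)cc1OCc1ccccc1 | intermediate
31 | tert-butyl 3-[2,4-bis(benzyloxy)-6-hydroxyphenyl]-3-oxopropanoate | CC(C)(C)OC(=O)CC(=O)c1c(O)cc(OCc2ccccc2)cc1OCc1ccccc1 | intermediate
32 | tert-butyl 2-[2,4-bis(benzyloxy)-6-hydroxybenzoyl]-3-[3,4-bis(benzyloxy)-5-Fl-phenyl]prop-2-enoate (E/Z mixture) | CC(C)(C)OC(=O)C(=Cc1cc(OCc2ccccc2)c(OCc2ccccc2)c(-c2c(OCc3ccccc3)cc3oc(-c4ccc(OCc5ccccc5)c(OCc5ccccc5)c4)cc(=O)c3c2OCc2ccccc2)c1)C(=O)c1c(O)cc(OCc2ccccc2)cc1OCc1ccccc1 | intermediate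
33 | tert-butyl (2S)-5,7-bis(benzyloxy)-2-[3,4-bis(benzyloxy)-5-Fl-phenyl]-4-oxochromane-3-carboxylate (C3 epimers and enol) | O=C1C(C(=O)OC(C)(C)C)[C@@H](c2cc(OCc3ccccc3)c(OCc3ccccc3)c(-c3c(OCc4ccccc4)cc4oc(-c5ccc(OCc6ccccc6)c(OCc6ccccc6)c5)cc(=O)c4c3OCc3ccccc3)c2)Oc2cc(OCc3ccccc3)cc(OCc3ccccc3)c21 | intermediate
34 | (2S)-5,7-bis(benzyloxy)-2-[3,4-bis(benzyloxy)-5-Fl-phenyl]-4-oxochromane-3-carboxylic acid | O=C1C(C(=O)O)[C@@H](c2cc(OCc3ccccc3)c(OCc3ccccc3)c(-c3c(OCc4ccccc4)cc4oc(-c5ccc(OCc6ccccc6)c(OCc6ccccc6)c5)cc(=O)c4c3OCc3ccccc3)c2)Oc2cc(OCc3ccccc3)cc(OCc3ccccc3)c21 | intermediate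
35 | (2S)-5,7-bis(benzyloxy)-2-[3,4-bis(benzyloxy)-5-Fl-phenyl]chroman-4-one | O=C1C[C@@H](c2cc(OCc3ccccc3)c(OCc3ccccc3)c(-c3c(OCc4ccccc4)cc4oc(-c5ccc(OCc6ccccc6)c(OCc6ccccc6)c5)cc(=O)c4c3OCc3ccccc3)c2)Oc2cc(OCc3ccccc3)cc(OCc3ccccc3)c21 | intermediate
36 | (2S)-2-{3,4-dihydroxy-5-[2-(3,4-dihydroxyphenyl)-5,7-dihydroxy-4-oxo-4H-chromen-6-yl]phenyl}-5,7-dihydroxychroman-4-one | O=C1C[C@@H](c2cc(O)c(O)c(-c3c(O)cc4oc(-c5ccc(O)c(O)c5)cc(=O)c4c3O)c2)Oc2cc(O)cc(O)c21 | target

Total step count: 19
Longest linear sequence: 14 steps (1–5, 8–11, 13, 14, 17–19)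

Steps most likely to fail

1. Step 8. The nucleophilic carbon of the ynol ether carries an ortho-substituted aryl group. Capture of the transient vinylketene may therefore be slower than vinylketene dimerisation, acylation of the product phenol by the ketene, or thermal decay of the siloxyalkyne.
Fallback, setting out from 4 and coming back at 26: the C6–C5' bond is made by cross-coupling on a preformed flavone.
- Miyaura borylation of 4 (B2pin2, PdCl2(dppf), KOAc, dioxane, 80 °C) gives 2-[3,4-bis(benzyloxy)-5-(4,4,5,5-tetramethyl-1,3,2-dioxaborolan-2-yl)phenyl]-1,3-dioxolane F1.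
- Commercial luteolin is benzylated at O7, O3' and O4' (BnBr, K2CO3, DMF; the chelated 5-OH stays free) to 7,3',4'-tri-O-benzylluteolin F2.
- F2 is iodinated ortho to the free 5-OH (BnNMe3ICl2, CaCO3, CH2Cl2/MeOH) to 7,3',4'-tri-O-benzyl-6-iodoluteolin F3.
- F3 is benzylated at O5 (BnBr, K2CO3, DMF, 60 °C) to 5,7,3',4'-tetra-O-benzyl-6-iodoluteolin F4.
- Suzuki–Miyaura coupling of F1 with F4 (Pd(OAc)2, SPhos, K3PO4, toluene/H2O, 90 °C) gives 26.

2. Step 18. The 6'-benzyloxy group and the very large aryl residue may lower facial selectivity. Reversible C–O bond formation may erode the enantiomeric purity before or during decarboxylation.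
Fallback, setting out from 27 and 29 and coming back at 35: racemic closure followed by kinetic resolution.
- Claisen–Schmidt condensation of 27 with 29 (KOH, EtOH/THF, 23 °C) gives the (E)-2'-hydroxychalcone F5.
- NaOAc in refluxing EtOH closes F5 to the racemic octabenzyl flavanone F6.
- Noyori-type asymmetric transfer hydrogenation (RhCl[(R,R)-TsDPEN](C5Me5), HCO2H/Et3N, EtOAc, 23 °C) reduces the 2R enantiomer to the cis-(2R,4R)-flavan-4-ol F7.
- The slow-reacting 2S ketone 35 is left behind and is separated by chromatography.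

3. Step 13. Oxidative addition and CO insertion at the doubly ortho-substituted, electron-rich iodide may be slow. Direct alkynylation without CO uptake would then lead to benzofuran closure, and 5-exo closure of the ynone is a further competing path.
Fallback, setting out from 24 and 22 and coming back at 25 and then 26: the acyl carbon is brought in by an organolithium acylation instead of by palladium and CO.
- Alkyne 24 is deprotonated (n-BuLi, THF, −78 °C) and treated with N-methoxy-N-methylcarbamoyl chloride to give 3-[3,4-bis(benzyloxy)phenyl]-N-methoxy-N-methylprop-2-ynamide F8.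
- Iodophenol 22 is converted with n-BuLi (2.1 equiv, THF, −78 °C) into the lithium 2-lithiophenoxide F9.
- F9 adds to F8 to give ynone 25, now isolated.
- Et2NH in DMF at 50 °C then closes 25 to 26.

Further compounds
F1 | step 8 | 2-[3,4-bis(benzyloxy)-5-(4,4,5,5-tetramethyl-1,3,2-dioxaborolan-2-yl)phenyl]-1,3-dioxolane | CC1(C)OB(c2cc(C3OCCO3)cc(OCc3ccccc3)c2OCc2ccccc2)OC1(C)C
F2 | step 8 | 7,3',4'-tri-O-benzylluteolin | O=c1cc(-c2ccc(OCc3ccccc3)c(OCc3ccccc3)c2)oc2cc(OCc3ccccc3)cc(O)c12
F3 | step 8 | 7,3',4'-tri-O-benzyl-6-iodoluteolin | O=c1cc(-c2ccc(OCc3ccccc3)c(OCc3ccccc3)c2)oc2cc(OCc3ccccc3)c(I)c(O)c12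
F4 | step 8 | 5,7,3',4'-tetra-O-benzyl-6-iodoluteolin | O=c1cc(-c2ccc(OCc3ccccc3)c(OCc3ccccc3)c2)oc2cc(OCc3ccccc3)c(I)c(OCc3ccccc3)c12
F5 | step 18 | (E)-1-[2,4-bis(benzyloxy)-6-hydroxyphenyl]-3-[3,4-bis(benzyloxy)-5-Fl-phenyl]prop-2-en-1-one | O=C(/C=C/c1cc(OCc2ccccc2)c(OCc2ccccc2)c(-c2c(OCc3ccccc3)cc3oc(-c4ccc(OCc5ccccc5)c(OCc5ccccc5)c4)cc(=O)c3c2OCc2ccccc2)c1)c1c(O)cc(OCc2ccccc2)cc1OCc1ccccc1
F6 | step 18 | racemic 5,7-bis(benzyloxy)-2-[3,4-bis(benzyloxy)-5-Fl-phenyl]chroman-4-one | O=C1CC(c2cc(OCc3ccccc3)c(OCc3ccccc3)c(-c3c(OCc4ccccc4)cc4oc(-c5ccc(OCc6ccccc6)c(OCc6ccccc6)c5)cc(=O)c4c3OCc3ccccc3)c2)Oc2cc(OCc3ccccc3)cc(OCc3ccccc3)c21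
F7 | step 18 | (2R,4R)-5,7-bis(benzyloxy)-2-[3,4-bis(benzyloxy)-5-Fl-phenyl]chroman-4-ol | O[C@@H]1C[C@H](c2cc(OCc3ccccc3)c(OCc3ccccc3)c(-c3c(OCc4ccccc4)cc4oc(-c5ccc(OCc6ccccc6)c(OCc6ccccc6)c5)cc(=O)c4c3OCc3ccccc3)c2)Oc2cc(OCc3ccccc3)cc(OCc3ccccc3)c21
F8 | step 13 | 3-[3,4-bis(benzyloxy)phenyl]-N-methoxy-N-methylprop-2-ynamide | CON(C)C(=O)C#Cc1ccc(OCc2ccccc2)c(OCc2ccccc2)c1
F9 | step 13 | lithium 3,5-bis(benzyloxy)-4-Ar-2-lithiophenoxide | [Li]Oc1cc(OCc2ccccc2)c(-c2cc(C3OCCO3)cc(OCc3ccccc3)c2OCc2ccccc2)c(OCc2ccccc2)c1[Li]
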